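In a one-step world, first order in starting material at constant enzyme (pseudo-first-order), the fraction left is a plain exponential of a single number, the dose: the natural logarithm of the charge over what remains. It grows with enzyme and time and does not depend on the charge.

| flask | starting material | enzyme | remark | time |
|---|---|---|---|---|
| maple | 6 mM | 0.11 µM | run made earlier |  |
| spring | 6.0 mM | 0.17 µM |  | 3.0 h |
| noon | 12 mM | 0.17 µM |  | 3.0 h |
| winter | 25 mM | 0.17 µM |  | 3.0 h |
| summer | 50 mM | 0.17 µM |  | 3.0 h |
| dusk | 100 mM | 0.17 µM |  | 3.0 h |

- maple (time / min: product / %): 2.00: 0.2; 6.00: 5.7; 10.0: 5.6; 15.0: 6.3; 20.0: 8.6; 30.0: 12.2; 40.0: 14.8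

(each reading ± 1 percentage point)

- [product] at the end for spring, noon, winter, summer, dusk, in this order
- the course of these numbers from the first flask to the last (rises all the way / falls, then rises / hardly changes / rises, then falls / falls all the way)

- "hardly changes" means that all values lie within two and a half points (for a concentration: within two and a half percent of the largest)
- no earlier run changes the charge of enzyme; that part of a forecast is a guess

The last maple reading, 14.8% product at 40.0 min, carries its scatter and gives maple a dose of 0.160. We scale this by time and, as a guess, by enzyme, and so reach the dose of a flask with 0.17 µM enzyme after 3.0 h, 1.11. The fraction left is then 32.8%, so our own reckoning gives 4.03 mM in spring and, with the dose held fixed, 67.2 mM in dusk.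

Now we turn the question round. For the row to fall from summer to dusk, the fraction made in dusk must drop below half of the fraction made in summer. Starting from our dose in summer, dusk would need a dose under 0.409. Maple has a single charge, 6 mM, so it shows nothing of how the dose moves with charge.

The forecast differs from our fixed dose, and its dusk value is lower than ours. It reads 4.3 mM, 7.2 mM, 10.7 mM, 13.2 mM and 14.7 mM, so the row rises all the way: “Substrate inhibition is possible but unsupported, so I expect a steady rise.”

The flasks give, from spring to dusk, 2.88 mM, 7.87 mM, 15.1 mM, 9.00 mM and 4.32 mM; the row rises, then falls, turning at 26 mM.

    starting material + enzyme → product + enzyme, rate k1*[starting material]^3*[enzyme]/(1 + ([starting material]/Kh1)^3) (8.98 mM, k = 2.73 × 10⁷ M⁻³ s⁻¹)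
    starting material + enzyme → spent catalyst (k = 28.6 M⁻¹ h⁻¹)

Read back from what was left, the dose is 0.655 in spring against our 1.11, and 0.0442 in dusk, under the 0.409 reckoned from our dose in summer. With concentrations as charged, the half-life of enzyme by the path to spent catalyst alone is 0.242 h in dusk, shorter than the 3.0 h of the run, and 4.0 h in spring. At 0.900 h, enzyme is 8.18% of the catalyst in dusk and 87.7% in spring.

Readings and results were generated by integration with constants of no real substance; scatter was added.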